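The runs stem from a simulated flask on assumed constants; noise was put on by code.

You put 3 questions to us, two orders at Tuesday's charge and one share for Saturday's flask, and you wanted a quick number to set beside your hunch; the flasks, readings and questions stand here.

| flask | X | E | time |
|---|---|---|---|
| Tuesday's | 300 mM | 900 mM |  |
| Sunday's | 180 mM | 780 mM |  |
| Thursday's | 150 mM | 900 mM |  |
| Saturday's | 65.0 mM | 900 mM | 130 min |

| run | time / min | [G] / mM |
|---|---|---|
| Tuesday's run | 4.7 | 1.3 |
| Tuesday's run | 14 | 7.0 |
| Tuesday's run | 27 | 16.4 |
| Tuesday's run | 43 | 32.7 |
| Tuesday's run | 61 | 58.9 |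
| Tuesday's run | 82 | 93.9 |
| Tuesday's run | 100 | 127.6 |
| Tuesday's run | 130 | 177.0 |
| Sunday's run | 4.7 | 0.9 |
| Sunday's run | 14 | 3.4 |
| Sunday's run | 27 | 6.2 |
| Sunday's run | 43 | 12.6 |
| Sunday's run | 61 | 18.1 |
| Sunday's run | 82 | 27.8 |
| Sunday's run | 100 | 37.8 |
| Sunday's run | 130 | 54.6 |
| Thursday's run | 4.7 | 1.3 |
| Thursday's run | 14 | 3.8 |
| Thursday's run | 27 | 6.5 |
| Thursday's run | 43 | 12.2 |
| Thursday's run | 61 | 16.9 |
| Thursday's run | 82 | 27.5 |
| Thursday's run | 100 | 33.2 |
| Thursday's run | 130 | 48.8 |

(standard deviation of a reading: 0.9 mM)

- Overall: X + E -> G.
- Constant volume, constant temperature.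
- The analysis sees a species whether free or bound.
- An order is taken over about fifteen percent of the charge, up and down.

* the exponent of [E] in the starting rate at the charge of the Tuesday's run (at the point where two percent of the X have become G)
* the exponent of [X] in the starting rate at the charge of the Tuesday's run (at the point where two percent of the X have become G) (one fixed amount of G, the same in the runs compared)
* G in the Saturday's run at 130 min, as a share of the X charged

We commit to a number of our own for the share and offer none for the orders.

1. Tuesday's flask and Thursday's flask have the same c(E), 900 mM, but different c(X), and at 130 min Tuesday's flask reads 59.0% of its X as G, a larger share than the 32.5% read in Thursday's flask.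

2. Dividing that difference by the difference in charge gives 0.00176 mM⁻¹, and this is the figure we carry, a reading with the scatter of its readings: the charge gain, the extra share of X turned by that time, at that c(E), for each mM more of X charged, as read between these two flasks.

3. Saturday's flask has the same c(E), and X is its limiting reagent, at 65.0 mM against 900 mM of E. Its c(X) lies 85.0 mM below Thursday's, so we walk down a straight line, an assumption carried beyond both measured charges, and reach 17.5%.

4. Your forecast gives 1 for the order in E, 0.95 for the order in X and 26% for Saturday's share, on the ground that “The G curves start slowly and then speed up, so G is autocatalytic.” Our share is lower than yours, and the two come from different reckonings.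

The flask gives 1.3 for the order in E, 1.1 for the order in X and 19.5% for Saturday's share.

    2 E ⇌ E2, settled at all times (0.3750 M⁻¹)
    X + E2 → G + E (0.009420 M⁻¹ min⁻¹)
    X + E + G → 2 G (0.1854 M⁻² min⁻¹)
    G + E → Z (0.004806 M⁻¹ min⁻¹)

With the charge gain of 0.00176 mM⁻¹, our line stood 2.0 percentage points below Saturday's share, and the forecast stood 6.5 points above it. Saturday's flask loses G to Z through the path from G + E: the run of Saturday's flask without that path reaches 24.2%, where the run with it reaches 19.5%, a difference of 4.7 points.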